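The readings come from a simulation with constants of no real substance; the scatter is artificial.

The row is read at 1.0 h after a feed of 8.0 min, so the charge of starting material has on average stood with the partner for 56.0 min. That mean replaces the feed, and in the flasks of the row it shifts the waiting time by at most 7.14%.

| flask | starting material | partner | scavenger | remark | time |
|---|---|---|---|---|---|
| red | 0.10 M (fed, over 8.0 min) | 0.031 M | 0.030 M | run made earlier |  |
| violet | 0.10 M (fed, over 8.0 min) | 0.35 M | 0.030 M | run made earlier |  |
| ochre | 0.10 M (fed, over 8.0 min) | 2.9 M | 0.030 M | run made earlier |  |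
| oak | 0.10 M (fed, over 8.0 min) | 0.0400 M | 0.0300 M |  | 1.0 h |
| larch | 0.10 M (fed, over 8.0 min) | 0.120 M | 0.0300 M |  | 1.0 h |
| ash | 0.10 M (fed, over 8.0 min) | 0.300 M | 0.0300 M |  | 1.0 h |
| alder | 0.10 M (fed, over 8.0 min) | 1.00 M | 0.0300 M |  | 1.0 h |
| elm | 0.10 M (fed, over 8.0 min) | 3.00 M | 0.0300 M |  | 1.0 h |

| red: time / min | red: mono adduct / % | violet: time / min | violet: mono adduct / % | ochre: time / min | ochre: mono adduct / % |
|---|---|---|---|---|---|
| 8.00 | 1.2 | 8.00 | 6.3 | 4.00 | 12.8 |
| 15.0 | 2.5 | 15.0 | 15.8 | 10.0 | 40.4 |
| 25.0 | 1.6 | 25.0 | 25.8 | 20.0 | 36.3 |
| 30.0 | 2.8 | 30.0 | 29.3 | 30.0 | 22.8 |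
| 40.0 | 5.2 | 40.0 | 33.7 | 40.0 | 15.9 |

(each reading ± 1 percentage point)

- percentages count the whole charge, also what has not yet gone in
- "hardly changes" means that all values lie within two and a half points (for a concentration: within two and a half percent of the largest)

1. [mono adduct] at the end for oak, larch, ash, alder, elm, in this order
2. the shape of the row from first to last (falls, then rises / rises all the way / hardly changes / falls all the way / rises, then falls)

The partner charge in ochre far exceeds the charge of starting material, and on that ground the reckoning made here assumes, as an approximation, that partner and time enter as a product. The reckoning made here calls this product the exposure, meaning partner charge times time since the mean moment of feeding, and draws mono adduct against it as a single curve.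

The curve starts from the violet reading at 15.0 min, which gives a slope of 0.0410 /M/min. Violet's last reading stands at an exposure of 12.6 M·min. A straight line would reach 51.7% there, but the reading is lower, at 33.7%, so the knee has been passed.

The top comes next. Ochre's tallest readings stand at 10.0 min and 20.0 min, with exposures of 17.4 M·min and 46.4 M·min. Midway between those times lies the turning exposure, the exposure at which mono adduct peaks: 31.9 M·min, a reading with a wide margin. Beyond it the curve falls, to 15.9% at 104 M·min.

Divided by the waiting time, the turning exposure puts the top of the row at 0.570 M. The margin stretches this from 0.311 M to 0.829 M, which still lies above ash and below alder.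

| Flask | Exposure | Forecast |
|---|---|---|
| oak | 2.24 M·min | 0.0085 M |
| larch | 6.72 M·min | 0.0215 M |
| ash | 16.8 M·min | 0.037 M |
| alder | 56.0 M·min | 0.032 M |
| elm | 168 M·min | 0.0045 M |

The forecast says “The row rises, peaks near ash, then falls.” It shares the shape, rises, then falls, with the reckoning made here, but the two differ on the place, since this reckoning sets the turn past ash.

    partner → decomposed reagent (k = 2.30 × 10⁻⁴ /s)
    partner + mono adduct → bis adduct + released group (k = 6.60 × 10⁻⁴ /M/s)
    scavenger + released group → scavenged by-product (k = 0.0140 /M/s)
    starting material + partner → mono adduct + released group (k = 0.00100 /M/s)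
    partner + bis adduct → tris adduct + released group (k = 4.70 × 10⁻⁴ /M/s)
    partner + released group ⇌ idle adduct, settled at all times (K = 24.0 /M)

The flasks give 0.00703 M, 0.0182 M, 0.0343 M, 0.0410 M and 0.00595 M, in the order asked, so the shape is rises, then falls. Alder stands tallest, and the row turns at 0.69 M, an exposure of 38.6 M·min against the turning exposure of 31.9 M·min. Counted by its partner charge, elm has 5.27 turning exposures behind it at 1.00 h, when 34% of that charge is left, and there it holds mono adduct at 5.95% and tris adduct at 71.3%.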